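## Retrosynthetic overview

- 19 ⇒ 16 + angelic acid (acylation of the C3 hydroxyl, placed last so the Z enoate meets no further reagent); 16 ⇒ 15 (dioxolane to acetyl); 15 ⇒ 13 + CH3I (alkenyl C–B to C–CH3).
- 13 ⇒ 8 + B2pin2 by cutting C2–C3. This opens dihydrofuran ring O1–C2–C3–C3a–C7a, the only ring that has to be made; the benzene ring is bought with 1.
- Feature used: C3 (the carbinol carbon) and C2 (carrying a 1-substituted vinyl group) are the two carbons of a homoallylic alcohol locked inside that five-membered ring, so a single allylmetal-to-aldehyde addition can make the bond and both stereocentres.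
- 8 ⇒ 1 in four steps: bromination at C5, Stille coupling with dioxolane formation in the same flask (the ketone is never free and the aldehyde never masked), O-propargylation, base isomerization to the aryloxyallene.

Key step: step 5

Assumption: the sense of induction of the bisphosphine in step 5 is not predicted here; whichever Ph-BPE antipode delivers the drawn enantiomer is to be used.

## Route

Step 1
Reactants: 1 2-hydroxy-3,4-dimethoxybenzaldehyde
Product: 2 5-bromo-2-hydroxy-3,4-dimethoxybenzaldehyde
Conditions: NBS (1.05 equiv), MeCN, 0 °C to rt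
Reagents that add atoms: N-bromosuccinimide, O=C1CCC(=O)N1Br
Why: Electrophilic aromatic bromination should go to C5 alone, because C5 is para to the free phenol, ortho to the 4-methoxy group and meta to the formyl group, whereas C6 is ortho to the aldehyde and activated only by the twisted 3-methoxy group.

Step 2
Reactants: 2 5-bromo-2-hydroxy-3,4-dimethoxybenzaldehyde; 3 tributyl(1-ethoxyvinyl)stannane
Product: 5 2-hydroxy-3,4-dimethoxy-5-(2-methyl-1,3-dioxolan-2-yl)benzaldehyde, via 1-ethoxyvinyl arene 4 (not isolated)
Conditions: 3 (1.2 equiv), PdCl2(PPh3)2 (5 mol%), toluene, 100 °C; then HOCH2CH2OH (5 equiv), PPTS (10 mol%), THF, rt; NaHCO3 quench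
Reagents that add atoms: tributyl(1-ethoxyvinyl)stannane, C=C(OCC)[Sn](CCCC)(CCCC)CCCC; ethylene glycol, OCCO
Why: Stille coupling of the aryl bromide gives enol ether 4, and acid-catalysed exchange of this electron-rich enol ether with the diol (protonation to an oxocarbenium ion, capture by glycol, loss of ethanol) should be far faster than acetalization of the hydrogen-bonded salicylaldehyde carbonyl, so the ketone appears directly as its dioxolane while the aldehyde stays free.

Step 3
Reactants: 5 2-hydroxy-3,4-dimethoxy-5-(2-methyl-1,3-dioxolan-2-yl)benzaldehyde; 6 propargyl bromide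
Product: 7 3,4-dimethoxy-5-(2-methyl-1,3-dioxolan-2-yl)-2-(prop-2-yn-1-yloxy)benzaldehyde
Conditions: 6 (1.3 equiv), K2CO3 (2 equiv), DMF, rt
Reagents that add atoms: propargyl bromide, C#CCBr
Why: Williamson ether synthesis, in which the phenoxide (made acidic by the ortho formyl group) displaces bromide from the propargylic halide under conditions that leave the ketal and the aldehyde untouched.

Step 4
Reactants: 7 3,4-dimethoxy-5-(2-methyl-1,3-dioxolan-2-yl)-2-(prop-2-yn-1-yloxy)benzaldehyde
Product: 8 3,4-dimethoxy-5-(2-methyl-1,3-dioxolan-2-yl)-2-(propa-1,2-dien-1-yloxy)benzaldehyde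
Conditions: KOtBu (0.3 equiv), THF, 0 °C to rt
Reagents that add atoms: none
Why: Base-mediated prototropic propargyl-to-allenyl isomerization of an aryl propargyl ether should stop at the aryloxyallene under catalytic alkoxide, and no aldol pathway is open because the aldehyde is non-enolizable and the ketone is masked.

Step 5
Reactants: 8 3,4-dimethoxy-5-(2-methyl-1,3-dioxolan-2-yl)-2-(propa-1,2-dien-1-yloxy)benzaldehyde; 9 bis(pinacolato)diboron
Product: 13 cis-(2R,3R)-6,7-dimethoxy-5-(2-methyl-1,3-dioxolan-2-yl)-2-[1-(4,4,5,5-tetramethyl-1,3,2-dioxaborolan-2-yl)ethenyl]-2,3-dihydro-1-benzofuran-3-ol, via Z-allylcopper 10 (not isolated), via copper alkoxide 11 (not isolated), via O-boryl ester 12 (not isolated)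
Conditions: CuCl (5 mol%), Ph-BPE (6 mol%; the antipode that leads to the 2R,3R series), NaOtBu (10 mol%), 9 (1.2 equiv), THF, 0 °C to rt; then pH 7 buffer/MeOH
Reagents that add atoms: bis(pinacolato)diboron, CC1(C)OB(OC1(C)C)B1OC(C)(C)C(C)(C)O1
Why: The copper boryl made from CuCl, NaOtBu, the bisphosphine and B2pin2 (monovalent copper) inserts the terminal C=C of the allene, with boron going to the central carbon and copper to CH2 from the side remote from the aryloxy group, so allylcopper 10 is Z; its oxygen-bearing γ-carbon then attacks the ortho aldehyde carbon through a closed six-membered chair-like transition state, alkoxide 11 is borylated by B2pin2 to give 12 and return the copper boryl, and work-up cleaves the O–B bond. The closest known reaction type is the copper-catalysed enantioselective borylative coupling of allenes with aldehydes and ketones, in its intramolecular form. Ring O1–C2–C3–C3a–C7a closes in the 5-exo-trig mode as C2–C3 forms. The cis relationship follows from the Z geometry: the aryloxy oxygen is axial on C2 and the aryl carbon equatorial on C3, the only chair arrangement that the short O1–C7a–C3a tether allows, and this puts the alkenyl group and the new alkoxide on the same face; the absolute configuration (2R,3R) is set by the aldehyde face that the chiral bisphosphine on copper exposes. The step needs borylcupration of the allene to outrun 1,2-addition of the copper boryl to the aldehyde, which the fast insertion of the unhindered terminal allene π bond and the absence of any protic additive (which would protonate 10 before it cyclizes) should secure, and γ-attack is favoured over α-attack because it closes a five-membered and not a seven-membered ring.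

Step 6
Reactants: 13 cis-(2R,3R)-6,7-dimethoxy-5-(2-methyl-1,3-dioxolan-2-yl)-2-[1-(4,4,5,5-tetramethyl-1,3,2-dioxaborolan-2-yl)ethenyl]-2,3-dihydro-1-benzofuran-3-ol; 14 iodomethane
Product: 15 (2R,3R)-6,7-dimethoxy-5-(2-methyl-1,3-dioxolan-2-yl)-2-(prop-1-en-2-yl)-2,3-dihydro-1-benzofuran-3-ol
Conditions: 14 (3 equiv), Pd2(dba)3 (2.5 mol%), P(o-tol)3 (10 mol%), K2CO3 (3 equiv), DMF/H2O (9:1), 60 °C
Reagents that add atoms: iodomethane, CI
Why: Suzuki–Miyaura coupling, in which iodomethane adds oxidatively to zerovalent palladium, the carbonate-activated alkenylboronate transmetalates and reductive elimination gives the isopropenyl group, with the bulky phosphine resisting quaternization by iodomethane and no bond to C2 or C3 being broken.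

Step 7
Reactants: 15 (2R,3R)-6,7-dimethoxy-5-(2-methyl-1,3-dioxolan-2-yl)-2-(prop-1-en-2-yl)-2,3-dihydro-1-benzofuran-3-ol
Product: 16 1-[(2R,3R)-3-hydroxy-6,7-dimethoxy-2-(prop-1-en-2-yl)-2,3-dihydro-1-benzofuran-5-yl]ethan-1-one
Conditions: PPTS (0.2 equiv), THF/H2O (4:1), rt
Reagents that add atoms: water, O
Why: Acid-catalysed ketal hydrolysis, which should proceed under very mild acid because the dioxolane of an ortho-methoxy, para-alkoxy aryl ketone ionizes easily, so the benzylic C3 carbinol and the allylic C2–O1 bond are not ionized and the freed acetyl group then deactivates the arene further.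

Step 8
Reactants: 16 1-[(2R,3R)-3-hydroxy-6,7-dimethoxy-2-(prop-1-en-2-yl)-2,3-dihydro-1-benzofuran-5-yl]ethan-1-one; 17 angelic acid
Product: 19 (2R,3R)-5-acetyl-6,7-dimethoxy-2-(prop-1-en-2-yl)-2,3-dihydro-1-benzofuran-3-yl (2Z)-2-methylbut-2-enoate, via mixed anhydride 18 (not isolated)
Conditions: 17 (3 equiv), 2,4,6-trichlorobenzoyl chloride (3 equiv), Et3N (6 equiv), toluene, rt; then 16, toluene, 80 °C
Reagents that add atoms: angelic acid, C/C=C(/C)C(=O)O
Why: Yamaguchi esterification, in which the alcohol attacks the unshielded angeloyl carbonyl of the mixed anhydride; leaving out DMAP avoids the conjugate addition–elimination that turns angelate into tiglate, and C3 keeps its configuration because its C–O bond is not broken.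

## Compound list

1 | 2-hydroxy-3,4-dimethoxybenzaldehyde | O=Cc1ccc(OC)c(OC)c1O | starting material
2 | 5-bromo-2-hydroxy-3,4-dimethoxybenzaldehyde | O=Cc1cc(Br)c(OC)c(OC)c1O | intermediate
3 | tributyl(1-ethoxyvinyl)stannane | C=C(OCC)[Sn](CCCC)(CCCC)CCCC | starting material
4 | 5-(1-ethoxyethenyl)-2-hydroxy-3,4-dimethoxybenzaldehyde | C=C(OCC)c1cc(C=O)c(O)c(OC)c1OC | intermediate (not isolated)
5 | 2-hydroxy-3,4-dimethoxy-5-(2-methyl-1,3-dioxolan-2-yl)benzaldehyde | O=Cc1cc(C2(C)OCCO2)c(OC)c(OC)c1O | intermediate
6 | propargyl bromide | C#CCBr | starting material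
7 | 3,4-dimethoxy-5-(2-methyl-1,3-dioxolan-2-yl)-2-(prop-2-yn-1-yloxy)benzaldehyde | C#CCOc1c(C=O)cc(C2(C)OCCO2)c(OC)c1OC | intermediate
8 | 3,4-dimethoxy-5-(2-methyl-1,3-dioxolan-2-yl)-2-(propa-1,2-dien-1-yloxy)benzaldehyde | C=C=COc1c(C=O)cc(C2(C)OCCO2)c(OC)c1OC | intermediate
9 | bis(pinacolato)diboron | CC1(C)OB(OC1(C)C)B1OC(C)(C)C(C)(C)O1 | starting material
10 | (Z)-3-aryloxy-2-(pinacolboryl)allylcopper derived from 8 (bisphosphine on copper not drawn) | [Cu]C/C(B1OC(C)(C)C(C)(C)O1)=C\Oc1c(C=O)cc(C2(C)OCCO2)c(OC)c1OC | intermediate (not isolated)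
11 | copper (2R,3R)-3-alkoxide of 13 (bisphosphine on copper not drawn) | C=C(B1OC(C)(C)C(C)(C)O1)[C@H]1Oc2c(cc(C3(C)OCCO3)c(OC)c2OC)[C@H]1O[Cu] | intermediate (not isolated)
12 | (2R,3R)-3-O-pinacolboryl ester of 13 | C=C(B1OC(C)(C)C(C)(C)O1)[C@H]1Oc2c(cc(C3(C)OCCO3)c(OC)c2OC)[C@H]1OB4OC(C)(C)C(C)(C)O4 | intermediate (not isolated)
13 | cis-(2R,3R)-6,7-dimethoxy-5-(2-methyl-1,3-dioxolan-2-yl)-2-[1-(4,4,5,5-tetramethyl-1,3,2-dioxaborolan-2-yl)ethenyl]-2,3-dihydro-1-benzofuran-3-ol | C=C(B1OC(C)(C)C(C)(C)O1)[C@H]1Oc2c(cc(C3(C)OCCO3)c(OC)c2OC)[C@H]1O | intermediate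
14 | iodomethane | CI | starting material
15 | (2R,3R)-6,7-dimethoxy-5-(2-methyl-1,3-dioxolan-2-yl)-2-(prop-1-en-2-yl)-2,3-dihydro-1-benzofuran-3-ol | C=C(C)[C@H]1Oc2c(cc(C3(C)OCCO3)c(OC)c2OC)[C@H]1O | intermediate
16 | 1-[(2R,3R)-3-hydroxy-6,7-dimethoxy-2-(prop-1-en-2-yl)-2,3-dihydro-1-benzofuran-5-yl]ethan-1-one | C=C(C)[C@H]1Oc2c(cc(C(C)=O)c(OC)c2OC)[C@H]1O | intermediate
17 | angelic acid, (2Z)-2-methylbut-2-enoic acid | C/C=C(/C)C(=O)O | starting material
18 | (2Z)-2-methylbut-2-enoic 2,4,6-trichlorobenzoic anhydride | C/C=C(/C)C(=O)OC(=O)c1c(Cl)cc(Cl)cc1Cl | intermediate (not isolated)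
19 | (2R,3R)-5-acetyl-6,7-dimethoxy-2-(prop-1-en-2-yl)-2,3-dihydro-1-benzofuran-3-yl (2Z)-2-methylbut-2-enoate (CNP0113631.1) | C=C(C)[C@H]1Oc2c(cc(C(C)=O)c(OC)c2OC)[C@H]1OC(=O)/C(C)=C\C | target

## Step count and risks

Total step count: 8. Longest linear sequence: 8 steps (1 to 19).

Steps most likely to fail:

Step 5. The copper boryl may add to the aldehyde carbonyl before it inserts the allene, or the bisphosphine may discriminate the aldehyde faces poorly, which would lower conversion to the ring or the enantiomeric purity. The fallback sets out from 8 and uses a nickel-catalysed methylative cyclization (Ni(cod)2 cat., Zn(CH3)2, THF, 0 °C): oxidative cyclization of allene and aldehyde at zerovalent nickel, methyl transfer from zinc and reductive elimination should form the same C2–C3 bond and deliver the cis 2-isopropenyl-3-ol directly, as the racemate. The racemate is 15 together with its mirror image, (2S,3S)-6,7-dimethoxy-5-(2-methyl-1,3-dioxolan-2-yl)-2-(prop-1-en-2-yl)-2,3-dihydro-1-benzofuran-3-ol F1, which would be removed by preparative chromatography on a chiral stationary phase. The route is rejoined at 15, and step 6 is then not needed.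

Step 4. The free aldehyde may be consumed under the alkoxide base, by alkoxide addition followed by hydride-transfer redox chemistry or by attack of the propargylic carbanion on the neighbouring carbonyl, before the triple bond has migrated. The fallback sets out from 7 and takes the aldehyde out of play during the isomerization. Reduction with NaBH4 in MeOH at 0 °C should give [3,4-dimethoxy-5-(2-methyl-1,3-dioxolan-2-yl)-2-(prop-2-yn-1-yloxy)phenyl]methanol F2. Isomerization of F2 with KOtBu (1.5 equiv) in THF should give [3,4-dimethoxy-5-(2-methyl-1,3-dioxolan-2-yl)-2-(propa-1,2-dien-1-yloxy)phenyl]methanol F3. Neutral benzylic oxidation of F3 with MnO2 in CH2Cl2 then returns the route to 8 without acid touching the allenyl ether or the ketal.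

Step 8. The Z double bond may isomerize to the E (tigloyl) geometry during activation or acyl transfer, or acylation of the hindered cis carbinol may be too slow without a nucleophilic catalyst. The fallback sets out from 16 and builds the Z alkene on the ester instead of bringing it in. Carbodiimide coupling (DCC, DMAP, CH2Cl2) with 2-[bis(2,2,2-trifluoroethoxy)phosphoryl]propanoic acid should give (2R,3R)-5-acetyl-6,7-dimethoxy-2-(prop-1-en-2-yl)-2,3-dihydro-1-benzofuran-3-yl 2-[bis(2,2,2-trifluoroethoxy)phosphoryl]propanoate F4, as a mixture of epimers at the phosphonate-bearing carbon. Still–Gennari olefination of F4 (KN(SiMe3)2, 18-crown-6, THF, −78 °C, then acetaldehyde) should give the Z trisubstituted enoate and so rejoin the route at 19.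

Further compounds
F1 | step 5 | (2S,3S)-6,7-dimethoxy-5-(2-methyl-1,3-dioxolan-2-yl)-2-(prop-1-en-2-yl)-2,3-dihydro-1-benzofuran-3-ol (enantiomer of 15, formed with 15 as the racemate) | C=C(C)[C@@H]1Oc2c(cc(C3(C)OCCO3)c(OC)c2OC)[C@@H]1O
F2 | step 4 | [3,4-dimethoxy-5-(2-methyl-1,3-dioxolan-2-yl)-2-(prop-2-yn-1-yloxy)phenyl]methanol | C#CCOc1c(CO)cc(C2(C)OCCO2)c(OC)c1OC
F3 | step 4 | [3,4-dimethoxy-5-(2-methyl-1,3-dioxolan-2-yl)-2-(propa-1,2-dien-1-yloxy)phenyl]methanol | C=C=COc1c(CO)cc(C2(C)OCCO2)c(OC)c1OC
F4 | step 8 | (2R,3R)-5-acetyl-6,7-dimethoxy-2-(prop-1-en-2-yl)-2,3-dihydro-1-benzofuran-3-yl 2-[bis(2,2,2-trifluoroethoxy)phosphoryl]propanoate | C=C(C)[C@H]1Oc2c(cc(C(C)=O)c(OC)c2OC)[C@H]1OC(=O)C(C)P(=O)(OCC(F)(F)F)OCC(F)(F)F
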